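**Assumption:** andrographolide, a bulk plant isolate sold at low cost, is taken as a cheap commercial starting material. Andrographolide numbering is used, with primed locants for the half that keeps the CH2–O butenolide.

## Retrosynthetic overview

1. Target 11 comes from bis-acetonide 10 by removal of two acetonides.
2. The C15–C12' bond and both linking stereocentres of 10 are traced back, through a Cope/Claisen relay, to the 2-furyl allyl ether 8. The key disconnection is the C16–O bond of 8, made from furyl triflate 5 and allylic alcohol 7 by Pd2(dba)3/RockPhos C–O coupling.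
3. Alcohol 7 comes from carbonate 3 by anti-SN2' borylation and C–B to C–O oxidation, which sets C12' from the natural C14 centre.
4. Triflate 5 comes from dienyl butenolide 4; both 4 and 3 come from acetonide 2, and 2 from andrographolide 1.
5. Ring order: both decalins and the CH2–O butenolide are carried from 1; the central butenolide is aromatised to a furan (5) and re-formed last (8 → 9 → 10).

## Route

**Step 1**
Reactants: 1 andrographolide
Product: 2 andrographolide 3,19-acetonide
Conditions: Me2C(OMe)2, PPTS (cat.), toluene/DMSO, 80 °C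
Reagents that add atoms: 2,2-dimethoxypropane, COC(C)(C)OC
Why: Acid-catalysed transacetalisation closes a six-membered 1,3-dioxane on the C3/C19 1,3-diol and leaves the hindered allylic C14-OH free; no stereocentre is touched.

**Step 2**
Reactants: 2 andrographolide 3,19-acetonide
Product: 3 14-O-(methoxycarbonyl)andrographolide 3,19-acetonide
Conditions: ClCO2Me, pyridine, CH2Cl2, 0 °C
Reagents that add atoms: methyl chloroformate, COC(=O)Cl
Why: O-acylation (carbonate formation) of the only free hydroxyl proceeds with retention at C14, and the low temperature avoids E1cB loss of the new leaving group.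

**Step 3**
Reactants: 2 andrographolide 3,19-acetonide
Product: 4 14-deoxy-11,12-didehydroandrographolide 3,19-acetonide
Conditions: basic Al2O3, pyridine, reflux
Reagents that add atoms: none
Why: Vinylogous E1cB dehydration (C11-H and C14-OH), the same reaction known for andrographolide itself, gives the conjugated (11E)-diene butenolide under thermodynamic control.

**Step 4**
Reactants: 4 14-deoxy-11,12-didehydroandrographolide 3,19-acetonide
Product: 5 furan-2-yl triflate of 4
Conditions: KN(SiMe3)2, THF, −78 °C; PhNTf2, −78 to 0 °C; used crude after filtration through neutral Al2O3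
Reagents that add atoms: N-phenylbis(trifluoromethanesulfonimide), O=S(=O)(N(c1ccccc1)S(=O)(=O)C(F)(F)F)C(F)(F)F
Why: Deprotonation at C15 gives the aromatic potassium 2-furanolate, which the hard sulfur electrophile captures on oxygen (enol triflate formation, the same enolisation used to make 2-silyloxyfurans).

**Step 5**
Reactants: 3 14-O-(methoxycarbonyl)andrographolide 3,19-acetonide
Product: 7 (12S)-14-deoxy-12-hydroxyandrographolide 3,19-acetonide, via allylboronate 6 (not isolated)
Conditions: B2pin2 (1.05 equiv), CuCl (5 mol%), Xantphos (5 mol%), KOtBu (10 mol%), THF, 0 °C to rt; then NaBO3·4H2O, THF/H2O, rt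
Reagents that add atoms: bis(pinacolato)diboron, CC1(C)OB(OC1(C)C)B1OC(C)(C)C(C)(C)O1 (boron of 6); sodium perborate, [Na+].[O-]OB=O (hydroxyl oxygen of 7)
Why: In this CuCl/Xantphos-catalysed γ-selective allylic borylation, LCu–Bpin adds to the alkylidene lactone on the face anti to the C14 carbonate and the carbonate then leaves anti (anti-SN2'), which sets C12 as S; perborate oxidation turns C–B into C–O with retention.

**Step 6 (key step)**
Reactants: 5 furan-2-yl triflate of 4; 7 (12S)-14-deoxy-12-hydroxyandrographolide 3,19-acetonide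
Product: 10 (12'S,15R)-bis(3,19-acetonide) of the target, via furyl ether 8 (not isolated), via Claisen furanone 9 (not isolated)
Conditions: Pd2(dba)3 (2.5 mol%), RockPhos (6 mol%), Cs2CO3 (1.5 equiv), toluene, 50 °C; filter through Celite; toluene, 100 °C
Reagents that add atoms: none
Why: Proposed new method: LPd(furyl)(OTf) from oxidative addition of 5 exchanges triflate for the alkoxide of 7 and closes the C16–O bond by reductive elimination (closest known: Buchwald–Hartwig-type Pd etherification of aryl triflates with secondary alcohols), and the 2-(allyloxy)-3-vinylfuran 8 then relays like an ortho-blocked allyl aryl ether, by a chair Claisen shift to C13 (C11' chain equatorial, furan ring exo) followed by a Cope shift on the same furanone face to C15 (closest known: para-Claisen rearrangement; Cope shift of 3-allylfuran-2(3H)-ones to 5-allylfuran-2(5H)-ones), so that both shifts are suprafacial on the allyl unit, the 12'S C–O centre is returned as the 12'S C–C centre, C15 is set R, the ether oxygen ends as the C16 carbonyl and both butenolides are restored.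

**Step 7**
Reactants: 10 (12'S,15R)-bis(3,19-acetonide) of the target
Product: 11 target compound
Conditions: AcOH/H2O (7:3), rt
Reagents that add atoms: none
Why: Mild acetal hydrolysis, the standard removal of 3,19-isopropylidene groups from andrographolides, frees the four hydroxyls without touching the butenolides, the exocyclic alkenes or any stereocentre.

## Compound list

1 | andrographolide ((12E,14S)-lactone, natural ent-labdane) | O=C1OC[C@@H](O)/C1=C\C[C@@H]1C(=C)CC[C@@H]2[C@](C)(CO)[C@H](O)CC[C@]21C | starting material

2 | andrographolide 3,19-acetonide (3,19-O-isopropylidene, 14S-OH free) | O=C1OC[C@@H](O)/C1=C\C[C@@H]1C(=C)CC[C@@H]2[C@]3(C)COC(C)(C)O[C@@H]3CC[C@]21C | intermediate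

3 | 14-O-(methoxycarbonyl)andrographolide 3,19-acetonide (14S) | O=C1OC[C@@H](OC(=O)OC)/C1=C\C[C@@H]1C(=C)CC[C@@H]2[C@]3(C)COC(C)(C)O[C@@H]3CC[C@]21C | intermediate

4 | 14-deoxy-11,12-didehydroandrographolide 3,19-acetonide ((11E)-diene, 13(14)-ene butenolide) | O=C1OCC=C1/C=C/[C@@H]1C(=C)CC[C@@H]2[C@]3(C)COC(C)(C)O[C@@H]3CC[C@]21C | intermediate

5 | furan-2-yl triflate of 4 (3-[(E)-2-(decalinyl)ethenyl]furan-2-yl trifluoromethanesulfonate, 3,19-acetonide) | O=S(=O)(Oc1occc1/C=C/[C@@H]1C(=C)CC[C@@H]2[C@]3(C)COC(C)(C)O[C@@H]3CC[C@]21C)C(F)(F)F | intermediate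

6 | (12S)-14-deoxy-12-(pinacolatoboryl)andrographolide 3,19-acetonide (13(14)-ene butenolide) | O=C1OCC=C1[C@@H](B1OC(C)(C)C(C)(C)O1)C[C@@H]1C(=C)CC[C@@H]2[C@]3(C)COC(C)(C)O[C@@H]3CC[C@]21C | intermediate

7 | (12S)-14-deoxy-12-hydroxyandrographolide 3,19-acetonide | O=C1OCC=C1[C@@H](O)C[C@@H]1C(=C)CC[C@@H]2[C@]3(C)COC(C)(C)O[C@@H]3CC[C@]21C | intermediate

8 | 2-furyl ether: O12' of 7 (12'S) bonded to C16 (furan C2) of the furan derived from 4, bis-acetonide | O=C1OCC=C1[C@@H](Oc1occc1/C=C/[C@@H]1C(=C)CC[C@@H]2[C@]3(C)COC(C)(C)O[C@@H]3CC[C@]21C)C[C@@H]1C(=C)CC[C@@H]2[C@]3(C)COC(C)(C)O[C@@H]3CC[C@]21C | intermediate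

9 | Claisen furanone: 3,3-disubstituted furan-2(3H)-one whose quaternary C13 carries the (E)-vinyl decalin and C14' of a (12'Z)-alkylidene lactone (C11' cis to the lactone C=O), bis-acetonide | O=C1OC=C[C@@]1(/C=C/[C@@H]1C(=C)CC[C@@H]2[C@]3(C)COC(C)(C)O[C@@H]3CC[C@]21C)[C@@H]1COC(=O)/C1=C\C[C@@H]1C(=C)CC[C@@H]2[C@]3(C)COC(C)(C)O[C@@H]3CC[C@]21C | intermediate

10 | (12'S,15R)-bis(3,19-acetonide) of the target | C=C1CC[C@@H]2[C@]3(C)COC(C)(C)O[C@@H]3CC[C@@]2(C)[C@@H]1/C=C/C1=C[C@H]([C@@H](C[C@@H]2C(=C)CC[C@@H]3[C@]4(C)COC(C)(C)O[C@@H]4CC[C@]32C)C2=CCOC2=O)OC1=O | intermediate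

11 | target CNP0220272.2, the (12'S,15R) C15–C12'-linked dimer | C=C1CC[C@@H]2[C@](C)(CO)[C@H](O)CC[C@@]2(C)[C@@H]1/C=C/C1=C[C@H]([C@@H](C[C@@H]2C(=C)CC[C@@H]3[C@](C)(CO)[C@H](O)CC[C@]32C)C2=CCOC2=O)OC1=O | target

## Step count and risks

Total steps: 7. Longest linear sequence: 5 (1 → 2 → 4 → 5 → 10 → 11, or 1 → 2 → 3 → 7 → 10 → 11).

**Step 6 (the proposed new step)** is the most likely to fail. The LPd(furyl)(OR) intermediate may undergo β-hydride elimination to the 12'-ketone, the alkoxide may attack sulfur of the triflate, or the relay may not keep to the chair Claisen path. The fallback uses known chemistry and joins the halves directly through carbon. It sets out from 4, which is enolised and silylated (TBSOTf, Et3N, CH2Cl2, 0 °C) to the 2-(tert-butyldimethylsilyloxy)furan F1. F1 is added to carbonate 3 by a fluoride-triggered vinylogous Mukaiyama–Michael addition with E1cB loss of the carbonate (tetrabutylammonium difluorotriphenylsilicate, THF, −78 °C). This comes back to the route at 10, with the C15 epimers separated by chromatography.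

**Step 5** can fail through base-induced elimination of 3 to 4, through direct substitution at C14, or through incomplete anti selectivity. The fallback sets out from 3 and installs the oxygen directly by SN2' acyloxylation with cesium 4-nitrobenzoate in DMF at 40 °C. This gives the 12-(4-nitrobenzoyloxy)-14-deoxy acetonide F2, whose 12S epimer is separated and methanolysed (K2CO3, MeOH, 0 °C). It comes back to the route at 7.

**Step 4** can fail because the electron-rich furyl triflate is labile, or because sulfonylation occurs on carbon. The fallback sets out from 4 and replaces the sulfonate/Pd2(dba)3 coupling by a Johnson–Claisen-type ketene-acetal exchange. O-Methylation of the potassium furanolate (KN(SiMe3)2, THF/DMPU, −78 °C; Me2SO4) gives the 2-methoxyfuran F3. Heating F3 with 7 and pivalic acid (10 mol%) in toluene at 110 °C over 4 Å molecular sieves exchanges methanol for the allylic alcohol and forms 8, which relays through 9. It comes back to the route at 10.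

## Further compounds

F1 | step 6 | 2-(tert-butyldimethylsilyloxy)furan of 4 (3,19-acetonide) | CC(C)(C)[Si](C)(C)Oc1occc1/C=C/[C@@H]1C(=C)CC[C@@H]2[C@]3(C)COC(C)(C)O[C@@H]3CC[C@]21C
F2 | step 5 | (12S)-14-deoxy-12-(4-nitrobenzoyloxy)andrographolide 3,19-acetonide | O=C1OCC=C1[C@@H](OC(=O)c1ccc([N+](=O)[O-])cc1)C[C@@H]1C(=C)CC[C@@H]2[C@]3(C)COC(C)(C)O[C@@H]3CC[C@]21C
F3 | step 4 | 2-methoxyfuran of 4 (3,19-acetonide) | COc1occc1/C=C/[C@@H]1C(=C)CC[C@@H]2[C@]3(C)COC(C)(C)O[C@@H]3CC[C@]21C
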